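Ring numbering: C1 carries the CH2O-aryl arm, C2 is CMe2, C3 carries OAc, C6 the methylidene. The cyclohexane is cut at C1–C2 and C3–C4. C2/C3 are read as an isobutyrate unit (C2 nucleophilic, C3 an ester carbonyl); the arc C1–C6–C5–C4 is a 2-carbomethoxy-1,3-diene whose ester carbon becomes the exocyclic methylene carbon, so C1 is a Michael acceptor and C4 a vinylogous donor. One pot, Mukaiyama–Michael addition then Dieckmann closure, builds the ring, the quaternary carbon and the C3 carbonyl; both alkene isomers of the diene ester converge. Reduction, reductive allylic transposition, lipase acetylation and Mitsunobu etherification complete the target.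

Key step: step 3

Remark: 1, 2, 7 and 15 are taken as commercial. All chiral compounds up to 12 are racemic; the absolute configuration is set in step 6 by a kinetic resolution, so that step can pass on at most half of its substrate.

Step 1
Reactants: 1 methyl but-3-enoate; 2 {[tert-butyl(dimethyl)silyl]oxy}acetaldehyde
Product: 4 methyl 4-{[tert-butyl(dimethyl)silyl]oxy}-2-ethenyl-3-hydroxybutanoate, via lithium dienolate 3 (not isolated)
Conditions: LiN(i-Pr)2, THF, −78 °C; then 2, −78 °C; aq. NH4Cl
Reagents that add atoms: none
Why: Aldol addition: the kinetic lithium dienolate of the β,γ-unsaturated ester should attack the aldehyde through its α-carbon, and the two stereocentres formed need no control because both are erased in step 2.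

Step 2
Reactants: 4 methyl 4-{[tert-butyl(dimethyl)silyl]oxy}-2-ethenyl-3-hydroxybutanoate
Product: 6 methyl 4-{[tert-butyl(dimethyl)silyl]oxy}-2-ethenylbut-2-enoate, via mesylate 5 (not isolated)
Conditions: MsCl, Et3N, CH2Cl2, 0 °C; then DBU, rt
Reagents that add atoms: none
Why: Mesylation followed by E1cB elimination through the acidic α-C–H should give the cross-conjugated 2-ethenyl enoate, and either alkene geometry serves in step 3.

Step 3
Reactants: 6 methyl 4-{[tert-butyl(dimethyl)silyl]oxy}-2-ethenylbut-2-enoate; 7 [(1-methoxy-2-methylprop-1-en-1-yl)oxy]trimethylsilane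
Product: 10 methyl 6-({[tert-butyl(dimethyl)silyl]oxy}methyl)-5,5-dimethyl-4-oxocyclohex-1-ene-1-carboxylate, via silyl ketene acetal 8 (not isolated), via potassium dienolate 9 (not isolated)
Conditions: Tf2NH (cat.), toluene, −78 to −40 °C, 6 added slowly to excess 7; then KOt-Bu, THF, −40 °C to rt; AcOH, −78 °C (one pot)
Reagents that add atoms: none
Why: Tf2NH and 7 should generate a silylium Lewis acid that activates the ester of 6, so that the dimethyl-substituted carbon of 7 adds to the only conjugated β-position (ring C1) and the silyl group is passed on to give the dienyl ketene acetal 8 (Mukaiyama–Michael addition, the elementary step of group-transfer chemistry), which forms the quaternary C2–tertiary C1 bond. KOt-Bu then frees the potassium dienolate 9, whose γ-carbon (ring C4) attacks the hindered methyl ester (ring C3) and expels methoxide; deprotonation of the resulting vinylogous β-keto ester drives this Dieckmann condensation, and cold acetic acid returns the β,γ-unsaturated ketone 10. The closest known reaction type is the tandem Michael–Claisen (Michael–Dieckmann) annulation of isobutyrate-type donors with unsaturated carbonyl acceptors. The cyclohexene ring closes in the 6-(enolendo)-exo-trig mode. The one new stereocentre (ring C1) is formed without control, so 10 is racemic, and both alkene isomers of 6 converge on it because ring C1 passes from sp2 to sp3 and the dienolate equilibrates. The step needs 1,4- over 1,2-addition and γ- over α-acylation: the soft ketene acetal and the cross-conjugated vinyl group (no 1,6-position) secure the first, the six- against four-membered ring the second, and slow addition of 6 to excess 7 keeps 8 from adding to a second molecule of 6.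

Step 4
Reactants: 10 methyl 6-({[tert-butyl(dimethyl)silyl]oxy}methyl)-5,5-dimethyl-4-oxocyclohex-1-ene-1-carboxylate (used crude)
Product: 11 rac-(1R,5S)-5-({[tert-butyl(dimethyl)silyl]oxy}methyl)-4-(hydroxymethyl)-6,6-dimethylcyclohex-3-en-1-ol
Conditions: i-Bu2AlH, CH2Cl2, −78 °C; aq. potassium sodium tartrate
Reagents that add atoms: none
Why: Hydride reduction should convert the ketone to the carbinol and the enoate to the allylic alcohol; at the ketone the hydride is expected to enter anti to the CH2OSi arm, which allylic 1,2-strain with the ester holds pseudo-axial and 1,3-syn to one carbonyl face, so that OH and the arm end up cis.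

Step 5
Reactants: 11 rac-(1R,5S)-5-({[tert-butyl(dimethyl)silyl]oxy}methyl)-4-(hydroxymethyl)-6,6-dimethylcyclohex-3-en-1-ol
Product: 12 rac-(1R,3S)-3-({[tert-butyl(dimethyl)silyl]oxy}methyl)-2,2-dimethyl-4-methylidenecyclohexan-1-ol
Conditions: 2-nitrobenzenesulfonohydrazide (NBSH), PPh3, DEAD, N-methylmorpholine, THF, −30 °C to rt
Reagents that add atoms: none
Why: Reductive 1,3-transposition of the primary allylic alcohol: Mitsunobu displacement by the sulfonyl hydrazide, loss of sulfinic acid and retro-ene loss of N2 from the allylic diazene should deliver hydrogen to the ring CH and leave the exocyclic methylene, while the hindered secondary alcohol and both stereocentres stay untouched.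

Step 6
Reactants: 12 rac-(1R,3S)-3-({[tert-butyl(dimethyl)silyl]oxy}methyl)-2,2-dimethyl-4-methylidenecyclohexan-1-ol
Product: 13 (1R,3S)-3-({[tert-butyl(dimethyl)silyl]oxy}methyl)-2,2-dimethyl-4-methylidenecyclohexyl acetate
Conditions: lipase from Burkholderia cepacia (immobilised), vinyl acetate, t-BuOMe, 35 °C, stopped near half conversion
Reagents that add atoms: vinyl acetate, C=COC(C)=O
Why: Lipase-catalysed transesterification as a kinetic resolution: by the empirical size rule for lipases the (1R)-carbinol, flanked by the quaternary carbon as the large and CH2 as the medium group, should be acylated with retention, which fixes both stereocentres of 13, while the (1S,3R)-enantiomer of 12 stays as the alcohol and is removed by chromatography.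

Step 7
Reactants: 13 (1R,3S)-3-({[tert-butyl(dimethyl)silyl]oxy}methyl)-2,2-dimethyl-4-methylidenecyclohexyl acetate
Product: 14 (1R,3S)-3-(hydroxymethyl)-2,2-dimethyl-4-methylidenecyclohexyl acetate
Conditions: HF·pyridine, pyridine, THF, 0 °C to rt
Reagents that add atoms: none
Why: Fluoride-mediated cleavage of the primary silyl ether (desilylation) under buffered conditions should leave the acetate, the exocyclic alkene and both stereocentres intact.

Step 8
Reactants: 14 (1R,3S)-3-(hydroxymethyl)-2,2-dimethyl-4-methylidenecyclohexyl acetate; 15 7-hydroxy-2H-chromen-2-one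
Product: 16 7-{[(1S,3R)-3-(acetyloxy)-2,2-dimethyl-6-methylidenecyclohexyl]methoxy}-2H-chromen-2-one
Conditions: PPh3, DIAD, THF, 0 °C to rt
Reagents that add atoms: none
Why: Mitsunobu etherification: the acidic phenol should displace the activated primary alcohol by an SN2 reaction at CH2, which touches neither stereocentre.

Compound list
1 | methyl but-3-enoate | C=CCC(=O)OC | starting material
2 | {[tert-butyl(dimethyl)silyl]oxy}acetaldehyde | O=CCO[Si](C)(C)C(C)(C)C | starting material
3 | lithium dienolate of 1 (lithium 1-methoxybuta-1,3-dien-1-olate; not isolated) | COC(O[Li])=CC=C | intermediate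
4 | methyl 4-{[tert-butyl(dimethyl)silyl]oxy}-2-ethenyl-3-hydroxybutanoate (racemic mixture of diastereomers) | COC(=O)C(C=C)C(O)CO[Si](C)(C)C(C)(C)C | intermediate
5 | methyl 4-{[tert-butyl(dimethyl)silyl]oxy}-2-ethenyl-3-[(methylsulfonyl)oxy]butanoate (not isolated) | COC(=O)C(C=C)C(OS(C)(=O)=O)CO[Si](C)(C)C(C)(C)C | intermediate
6 | methyl 4-{[tert-butyl(dimethyl)silyl]oxy}-2-ethenylbut-2-enoate (either or both alkene isomers) | COC(=O)C(C=C)=CCO[Si](C)(C)C(C)(C)C | intermediate
7 | [(1-methoxy-2-methylprop-1-en-1-yl)oxy]trimethylsilane (methyl trimethylsilyl dimethylketene acetal) | COC(O[Si](C)(C)C)=C(C)C | starting material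
8 | methyl 3-({[tert-butyl(dimethyl)silyl]oxy}methyl)-4-{methoxy[(trimethylsilyl)oxy]methylidene}-2,2-dimethylhex-5-enoate (racemic; not isolated) | COC(=O)C(C)(C)C(CO[Si](C)(C)C(C)(C)C)C(C=C)=C(OC)O[Si](C)(C)C | intermediate
9 | potassium dienolate formed from 8 by loss of the trimethylsilyl group (racemic; not isolated) | COC(=O)C(C)(C)C(CO[Si](C)(C)C(C)(C)C)C(C=C)=C(OC)[O-].[K+] | intermediate
10 | methyl 6-({[tert-butyl(dimethyl)silyl]oxy}methyl)-5,5-dimethyl-4-oxocyclohex-1-ene-1-carboxylate (racemic) | COC(=O)C1=CCC(=O)C(C)(C)C1CO[Si](C)(C)C(C)(C)C | intermediate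
11 | rac-(1R,5S)-5-({[tert-butyl(dimethyl)silyl]oxy}methyl)-4-(hydroxymethyl)-6,6-dimethylcyclohex-3-en-1-ol (cis racemate; SMILES shows the enantiomer that is carried on) | OCC1=CC[C@@H](O)C(C)(C)[C@H]1CO[Si](C)(C)C(C)(C)C | intermediate
12 | rac-(1R,3S)-3-({[tert-butyl(dimethyl)silyl]oxy}methyl)-2,2-dimethyl-4-methylidenecyclohexan-1-ol (cis racemate; SMILES shows the enantiomer that is carried on) | C=C1CC[C@@H](O)C(C)(C)[C@H]1CO[Si](C)(C)C(C)(C)C | intermediate
13 | (1R,3S)-3-({[tert-butyl(dimethyl)silyl]oxy}methyl)-2,2-dimethyl-4-methylidenecyclohexyl acetate | C=C1CC[C@@H](OC(C)=O)C(C)(C)[C@H]1CO[Si](C)(C)C(C)(C)C | intermediate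
14 | (1R,3S)-3-(hydroxymethyl)-2,2-dimethyl-4-methylidenecyclohexyl acetate | C=C1CC[C@@H](OC(C)=O)C(C)(C)[C@H]1CO | intermediate
15 | 7-hydroxy-2H-chromen-2-one (umbelliferone) | Oc1ccc2ccc(=O)oc2c1 | starting material
16 | 7-{[(1S,3R)-3-(acetyloxy)-2,2-dimethyl-6-methylidenecyclohexyl]methoxy}-2H-chromen-2-one | C=C1CC[C@@H](OC(C)=O)C(C)(C)[C@H]1COc1ccc2ccc(=O)oc2c1 | target

Total step count: 8. Longest linear sequence: 8 steps (1 or 2 to 16).

Steps most likely to fail

Step 3. The conjugate addition may stall at the hindered β-carbon. The ketene acetal 8 may add through its γ-carbon to further 6 (oligomerisation). The ring closure onto the neopentyl-type ester may lose out to retro-Michael cleavage, or 10 may drift into conjugation with the ketone before it is reduced. Fallback, from 6 back to 10: a thermal inverse-electron-demand Diels–Alder reaction of 6 with 1,1-dimethoxy-2-methylprop-1-ene (COC(OC)=C(C)C; toluene, sealed tube, about 110 °C) should form both ring bonds in one neutral, concerted step. It should give methyl 6-({[tert-butyl(dimethyl)silyl]oxy}methyl)-4,4-dimethoxy-5,5-dimethylcyclohex-1-ene-1-carboxylate F1. Mild hydrolysis of the ketal (PPTS, wet acetone) then gives 10.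

Step 6. Acylation may be too slow or too unselective at a carbinol that sits next to a quaternary carbon, so that the acetate is formed with insufficient enantiomeric purity. Fallback, from 12 back to 13: racemic 12 is esterified with (2S)-2-methoxy-2-phenylacetic acid (DCC, DMAP, CH2Cl2) and the two diastereomeric esters are separated on silica. The wanted ester, (1R,3S)-3-({[tert-butyl(dimethyl)silyl]oxy}methyl)-2,2-dimethyl-4-methylidenecyclohexyl (2S)-2-methoxy-2-phenylacetate F2, is saponified (LiOH, THF–MeOH–H2O) to the single-enantiomer alcohol (1R,3S)-3-({[tert-butyl(dimethyl)silyl]oxy}methyl)-2,2-dimethyl-4-methylidenecyclohexan-1-ol F3. Acetylation (Ac2O, DMAP, pyridine) then gives 13.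

Step 8. The SN2 displacement at the β-branched CH2 may be slow, so that the activated alcohol is lost to hydrazide alkylation or to elimination towards the exocyclic diene. Fallback, from 14 to 16: 14 is first converted (MsCl, Et3N, CH2Cl2, 0 °C) into the isolable (1R,3S)-3-{[(methylsulfonyl)oxy]methyl}-2,2-dimethyl-4-methylidenecyclohexyl acetate F4. The preformed caesium phenoxide of 15 (Cs2CO3, DMF, 60 °C) then displaces the mesylate to give 16.

Further compounds
F1 | step 3 | methyl 6-({[tert-butyl(dimethyl)silyl]oxy}methyl)-4,4-dimethoxy-5,5-dimethylcyclohex-1-ene-1-carboxylate (racemic) | COC(=O)C1=CCC(OC)(OC)C(C)(C)C1CO[Si](C)(C)C(C)(C)C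
F2 | step 6 | (1R,3S)-3-({[tert-butyl(dimethyl)silyl]oxy}methyl)-2,2-dimethyl-4-methylidenecyclohexyl (2S)-2-methoxy-2-phenylacetate | C=C1CC[C@@H](OC(=O)[C@@H](OC)c2ccccc2)C(C)(C)[C@H]1CO[Si](C)(C)C(C)(C)C
F3 | step 6 | (1R,3S)-3-({[tert-butyl(dimethyl)silyl]oxy}methyl)-2,2-dimethyl-4-methylidenecyclohexan-1-ol (single enantiomer) | C=C1CC[C@@H](O)C(C)(C)[C@H]1CO[Si](C)(C)C(C)(C)C
F4 | step 8 | (1R,3S)-3-{[(methylsulfonyl)oxy]methyl}-2,2-dimethyl-4-methylidenecyclohexyl acetate | C=C1CC[C@@H](OC(C)=O)C(C)(C)[C@H]1COS(C)(=O)=O
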